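**Plan** (labdane numbering: ring A = C-1 to C-5 and C-10; ring B = C-5 to C-10; side chain C-11 to C-16 on C-9)

- Retrosynthesis: cut C-9–C-11 together with a 1,3-transposition of the C-7 carbonyl to C-9 (side-chain alkyllithium from (R)-linalool plus a decalin enone); take the C-6 oxygen back to a C-6 ketone; cut ring A at C-1–C-2 and C-3–C-4, which removes the unsubstituted C-2–C-3 unit and leaves a ring B cyclohexenone; take the two C-10 substituents back to (R)-carvone.
- Enabling feature: in ring A, C-4 is a gem-dimethyl carbon on C-5 (the tertiary radical formed by H-atom addition to the carvone isopropenyl group) and C-1 is a CH2 on the quaternary C-10 (a non-enolisable aldehyde). They are 1,4-related across the C-5–C-10 ring-fusion bond and C-2–C-3 bears no substituent, so a vinylphosphonium salt can serve as radical acceptor at C-3 and as ylide at C-2.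
- Forward order: ring B (carvone) → quaternary C-10 → ring A by radical/ylide annulation → alkene reduction → C-6 ketone, then 6β-alcohol → side chain joined at C-9 → acetate → oxidative transposition to the C-7 enone → desilylation.
- Stereochemistry: C-5 from (R)-carvone; C-10 by enolate hydroxymethylation anti to isopropenyl; C-6 by hydride attack on the α face, anti to the axial C-10 and 4β methyl groups; C-13 from (R)-linalool.

Key step: step 4

Remark: commercial (R)-(−)-carvone and (R)-(−)-linalool are assumed to be of high enantiomeric purity, so that C-5 and C-13 are defined by the starting materials.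

**Step 1**
Reactants: 1 (R)-(−)-carvone
Product: 3 (5R)-2,6-dimethyl-5-(prop-1-en-2-yl)cyclohex-2-en-1-one (6-methylcarvone; C-6 epimer mixture), via lithium dienolate 2 (not isolated)
Conditions: LiN(i-Pr)2, THF, −78 °C; MeI, −78 to 0 °C
Reagents that add atoms: iodomethane, CI
Why: Kinetic α′-deprotonation gives the cross-conjugated lithium dienolate, whose C-alkylation (enolate alkylation) installs the future C-10 methyl group; the epimer mixture at this carbon is erased when it is enolised again in step 2.

**Step 2**
Reactants: 3 6-methylcarvone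
Product: 5 (5S,6R)-6-(hydroxymethyl)-2,6-dimethyl-5-(prop-1-en-2-yl)cyclohex-2-en-1-one (CH2OH trans to isopropenyl), via lithium enolate 4 (not isolated)
Conditions: LiN(i-Pr)2, THF, −78 °C; CH2O (gas, from cracked paraformaldehyde), −78 °C; AcOH, −78 °C
Reagents that add atoms: formaldehyde, C=O
Why: Aldol addition of the tetrasubstituted enolate to formaldehyde should occur on the face anti to the neighbouring isopropenyl group, so the quaternary carbon (future C-10) carries CH2OH trans and CH3 cis to isopropenyl, and the cold acidic quench prevents retro-aldol.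

**Step 3**
Reactants: 5 hydroxymethyl ketone
Product: 6 (1R,6S)-1,3-dimethyl-2-oxo-6-(prop-1-en-2-yl)cyclohex-3-ene-1-carbaldehyde (formyl trans to isopropenyl)
Conditions: Dess–Martin periodinane, NaHCO3, CH2Cl2, 0 °C to rt
Reagents that add atoms: none
Why: Dess–Martin oxidation of the neopentyl primary alcohol under buffered, non-basic conditions should give the non-enolisable β-keto aldehyde without retro-aldol or deformylation.

**Step 4**
Reactants: 6 keto aldehyde; 7 vinyltriphenylphosphonium bromide
Product: 10 (4aS,8aS)-2,5,5,8a-tetramethyl-4a,5,6,8a-tetrahydronaphthalen-1(4H)-one (trans-fused; ring A C-1=C-2 alkene), via phosphonium salt 8 (not isolated), via ylide 9 (not isolated)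
Conditions: Fe(acac)3 (0.5 equiv), Ph(i-PrO)SiH2, 7 (1.3 equiv), i-PrOH/CH2Cl2, rt; concentrate; KN(SiMe3)2, THF, −78 °C to rt
Reagents that add atoms: none
Why: Proposed new method: an iron hydride generated from Fe(acac)3 and the silane transfers a hydrogen atom to the CH2 terminus of the isopropenyl group (Markovnikov HAT, which also creates the second C-4 methyl), the tertiary C-4 radical adds to the unsubstituted terminus of 7 (Giese addition, C-3–C-4 bond), and the α-phosphonio radical is reduced by divalent iron and protonated to salt 8, from which KN(SiMe3)2 liberates ylide 9 that closes onto the neopentyl aldehyde by intramolecular Wittig olefination (C-1–C-2 bond, loss of Ph3PO). The closest known reaction types are iron-hydride HAT-initiated Giese couplings of 1,1-disubstituted alkenes, HAT-initiated radical conjugate addition–aldol annulations, radical addition to vinylphosphonium salts followed by Wittig olefination under photoredox conditions, and the Schweizer annulation; new is the use of a vinylphosphonium salt as acceptor under HAT conditions with an annulative Wittig finish. Ring A closes in the second event as a six-membered ring by 6-exo-trig attack of the ylide carbon on the aldehyde and syn-elimination from the oxaphosphetane, which can only give the cis ring alkene. No stereocentre is created (C-4 carries two methyl groups); the trans ring fusion is already defined by the C-5 centre of carvone and by the trans disposition of formyl and isopropenyl set in step 2. The step needs HAT to the electron-rich isopropenyl group and not to the enone (secured by the polarity of the metal hydride), capture of the nucleophilic tertiary radical by the cationic acceptor and not by the enone (its only intramolecular options are a four-membered ring or polarity-mismatched attack at the enone α-carbon), and Wittig closure at the aldehyde and not at the ring ketone (that closure would give a bridgehead alkene), while the hindered alcohol and the non-nucleophilic base spare the deformylation-prone β-keto aldehyde.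

**Step 5**
Reactants: 10 bicyclic dienone
Product: 11 (4aS,8aS)-2,5,5,8a-tetramethyl-4a,5,6,7,8,8a-hexahydronaphthalen-1(4H)-one (trans-decalin enone; C-9 ketone, C-7=C-8 alkene)
Conditions: H2 (1 atm), RhCl(PPh3)3 (cat.), benzene, rt
Reagents that add atoms: none
Why: Homogeneous hydrogenation with RhCl(PPh3)3 should reduce the isolated cis-disubstituted ring A alkene and leave the trisubstituted, conjugated enone alkene untouched.

**Step 6**
Reactants: 11 decalin enone
Product: 12 (4aS,8aS)-2,5,5,8a-tetramethyl-4a,5,6,7,8,8a-hexahydronaphthalene-1,4-dione (7-ene-6,9-dione)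
Conditions: Pd(OH)2/C (cat.), t-BuOOH, K2CO3, CH2Cl2, 0 °C to rt
Reagents that add atoms: tert-butyl hydroperoxide, CC(C)(C)OO
Why: Palladium-mediated tert-butylperoxy radical allylic oxidation should convert the only allylic CH2 (C-6, γ to the C-9 carbonyl) into a ketone to give the ene-1,4-dione, with C-5 remaining in the more stable trans-fused configuration.

**Step 7**
Reactants: 12 ene-dione
Product: 13 (4R,4aS,8aS)-4-hydroxy-2,5,5,8a-tetramethyl-4a,5,6,7,8,8a-hexahydronaphthalen-1(4H)-one (6β-hydroxy-7-en-9-one)
Conditions: NaBH4, CeCl3·7H2O, MeOH, −78 °C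
Reagents that add atoms: none
Why: Luche 1,2-reduction should select the C-6 carbonyl (flanked by CH and =CH) over the C-9 carbonyl (flanked by the quaternary C-10 and the methyl-bearing sp2 carbon), and hydride enters from the α face, anti to the axial C-10 and 4β methyl groups, which gives the axial 6β-alcohol.

**Step 8**
Reactants: 14 (R)-(−)-linalool
Product: 15 (R)-triethyl[(3,7-dimethylocta-1,6-dien-3-yl)oxy]silane
Conditions: Et3SiOTf, 2,6-lutidine, CH2Cl2, 0 °C
Reagents that add atoms: triethylsilyl trifluoromethanesulfonate, CC[Si](CC)(CC)OS(=O)(=O)C(F)(F)F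
Why: Silylation of the tertiary allylic alcohol with the silyl triflate (silyl ether protection) masks the C-13 carbinol against the later organolithium and chromium steps.

**Step 9**
Reactants: 15 silyl ether
Product: 16 (R)-4-methyl-4-(triethylsilyloxy)hex-5-enal
Conditions: O3/O2 (1 equiv, dosed), pyridine, CH2Cl2, −78 °C
Reagents that add atoms: ozone, [O-][O+]=O
Why: Ozonolysis should be selective because ozone reacts much faster with the electron-rich trisubstituted alkene than with the hindered vinyl group next to the silyloxy carbon, and pyridine converts the carbonyl oxide directly into the aldehyde.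

**Step 10**
Reactants: 16 aldehyde
Product: 17 (R)-4-methyl-4-(triethylsilyloxy)hex-5-enoic acid
Conditions: NaClO2, NaH2PO4, 2-methyl-2-butene, t-BuOH/H2O, 0 °C to rt
Reagents that add atoms: sodium chlorite, [Na+].[O-]Cl=O
Why: Pinnick oxidation converts the aldehyde into the acid under mildly acidic buffer, with the excess trisubstituted alkene scavenging hypochlorite before it can touch the vinyl group.

**Step 11**
Reactants: 17 acid
Product: 19 (R)-triethyl[(5-iodo-3-methylpent-1-en-3-yl)oxy]silane, via Barton ester 18 (not isolated)
Conditions: 2-mercaptopyridine N-oxide, DCC, DMAP (cat.), CH2Cl2, rt, dark; then CHI3, hν (tungsten lamp), reflux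
Reagents that add atoms: iodoform, IC(I)I
Why: Barton decarboxylative iodination: photolysis of the thiohydroxamate ester gives the primary radical one carbon shorter, which abstracts iodine from iodoform and has no favourable cyclisation onto the vinyl group (only 4-exo or 5-endo modes).

**Step 12**
Reactants: 13 6β-hydroxy enone; 19 iodide
Product: 22 (13R)-13-(triethylsilyloxy)labda-7,14-diene-6β,9-diol (9β-hydroxy epimer drawn; side chain α; the C-9 configuration is inconsequential), via lithium alkoxide 20 (not isolated), via alkyllithium 21 (not isolated)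
Conditions: 19 (2.3 equiv), t-BuLi (4.6 equiv), Et2O/pentane, −78 °C; add 13 in Et2O, −78 to −20 °C; aq NH4Cl
Reagents that add atoms: none
Why: Iodine–lithium exchange (in ether/pentane at −78 °C, where oxygen-to-carbon silyl migration is slow) gives the primary alkyllithium, the first equivalent of which converts the 6β-hydroxyl into its lithium alkoxide (no amine or other proton source is left to quench the reagent) while the second undergoes 1,2-addition to the C-9 ketone, which has no α′-hydrogen, from the face anti to the C-10 methyl group; the new carbinol centre is destroyed in step 14.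

**Step 13**
Reactants: 22 diol
Product: 23 (13R)-6β-acetoxy-13-(triethylsilyloxy)labda-7,14-dien-9-ol
Conditions: Ac2O, DMAP, Et3N, CH2Cl2, rt
Reagents that add atoms: acetic anhydride, CC(=O)OC(C)=O
Why: DMAP-catalysed acylation should acetylate only the secondary 6β-hydroxyl, because the tertiary C-9 hydroxyl and the silylated tertiary C-13 oxygen are inert under these conditions.

**Step 14**
Reactants: 23 acetoxy tertiary allylic alcohol
Product: 24 (13R)-6β-acetoxy-13-(triethylsilyloxy)labda-8,14-dien-7-one
Conditions: pyridinium chlorochromate (C5H5NH[CrO3Cl]), 4 Å molecular sieves, CH2Cl2, rt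
Reagents that add atoms: pyridinium chlorochromate, [O-][Cr](=O)(=O)Cl.c1cc[nH+]cc1
Why: Babler–Dauben oxidative transposition: the chromate ester of the tertiary allylic alcohol undergoes a [3,3] shift to C-7 and is oxidised by hexavalent chromium to the enone, which places the alkene in the tetrasubstituted C-8=C-9 position without enolising C-6.

**Step 15**
Reactants: 24 silyl ether
Product: 25 (13R)-6β-acetoxy-13-hydroxylabda-8,14-dien-7-one (target, CNP0328351.1)
Conditions: HF·pyridine, pyridine, THF, 0 °C to rt
Reagents that add atoms: none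
Why: Fluoride-mediated desilylation under buffered, weakly acidic conditions should free the tertiary allylic alcohol without acyl migration, C-6 epimerisation or ionisation at C-13.

**Compound list**

1 | (R)-(−)-carvone | O=C1C(C)=CC[C@@H](C(C)=C)C1 | starting material
2 | lithium dienolate of 1 | [Li+].[O-]C1=C[C@H](C(C)=C)CC=C1C | intermediate
3 | (5R)-2,6-dimethyl-5-(prop-1-en-2-yl)cyclohex-2-en-1-one, C-6 epimer mixture | O=C1C(C)=CC[C@@H](C(C)=C)C1C | intermediate
4 | lithium enolate of 3 | [Li+].[O-]C1=C(C)[C@H](C(C)=C)CC=C1C | intermediate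
5 | (5S,6R)-6-(hydroxymethyl)-2,6-dimethyl-5-(prop-1-en-2-yl)cyclohex-2-en-1-one | O=C1C(C)=CC[C@@H](C(C)=C)[C@]1(C)CO | intermediate
6 | (1R,6S)-1,3-dimethyl-2-oxo-6-(prop-1-en-2-yl)cyclohex-3-ene-1-carbaldehyde | O=C1C(C)=CC[C@@H](C(C)=C)[C@]1(C)C=O | intermediate
7 | vinyltriphenylphosphonium bromide | C=C[P+](c1ccccc1)(c1ccccc1)c1ccccc1.[Br-] | starting material
8 | phosphonium salt (Giese adduct of 6 and 7) | [Br-].O=C1C(C)=CC[C@@H](C(C)(C)CC[P+](c2ccccc2)(c2ccccc2)c2ccccc2)[C@]1(C)C=O | intermediate
9 | phosphorus ylide from 8 | O=C1C(C)=CC[C@@H](C(C)(C)CC=P(c2ccccc2)(c2ccccc2)c2ccccc2)[C@]1(C)C=O | intermediate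
10 | (4aS,8aS)-2,5,5,8a-tetramethyl-4a,5,6,8a-tetrahydronaphthalen-1(4H)-one | O=C1C(C)=CC[C@H]2C(C)(C)CC=C[C@]12C | intermediate
11 | (4aS,8aS)-2,5,5,8a-tetramethyl-4a,5,6,7,8,8a-hexahydronaphthalen-1(4H)-one | O=C1C(C)=CC[C@H]2C(C)(C)CCC[C@]12C | intermediate
12 | (4aS,8aS)-2,5,5,8a-tetramethyl-4a,5,6,7,8,8a-hexahydronaphthalene-1,4-dione | O=C1C(C)=CC(=O)[C@H]2C(C)(C)CCC[C@]12C | intermediate
13 | (4R,4aS,8aS)-4-hydroxy-2,5,5,8a-tetramethyl-4a,5,6,7,8,8a-hexahydronaphthalen-1(4H)-one | O=C1C(C)=C[C@@H](O)[C@H]2C(C)(C)CCC[C@]12C | intermediate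
14 | (R)-(−)-linalool | C=C[C@](C)(O)CCC=C(C)C | starting material
15 | (R)-triethyl[(3,7-dimethylocta-1,6-dien-3-yl)oxy]silane | C=C[C@](C)(O[Si](CC)(CC)CC)CCC=C(C)C | intermediate
16 | (R)-4-methyl-4-(triethylsilyloxy)hex-5-enal | C=C[C@](C)(O[Si](CC)(CC)CC)CCC=O | intermediate
17 | (R)-4-methyl-4-(triethylsilyloxy)hex-5-enoic acid | C=C[C@](C)(O[Si](CC)(CC)CC)CCC(=O)O | intermediate
18 | 2-thioxopyridin-1(2H)-yl ester of 17 (Barton ester) | C=C[C@](C)(O[Si](CC)(CC)CC)CCC(=O)On1ccccc1=S | intermediate
19 | (R)-triethyl[(5-iodo-3-methylpent-1-en-3-yl)oxy]silane | C=C[C@](C)(O[Si](CC)(CC)CC)CCI | intermediate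
20 | lithium alkoxide of 13 | [Li+].O=C1C(C)=C[C@@H]([O-])[C@H]2C(C)(C)CCC[C@]12C | intermediate
21 | (R)-[3-methyl-3-(triethylsilyloxy)pent-4-en-1-yl]lithium | C=C[C@](C)(O[Si](CC)(CC)CC)CC[Li] | intermediate
22 | (13R)-13-(triethylsilyloxy)labda-7,14-diene-6β,9-diol (9β-OH drawn) | C=C[C@](C)(O[Si](CC)(CC)CC)CC[C@]1(O)C(C)=C[C@@H](O)[C@H]2C(C)(C)CCC[C@]12C | intermediate
23 | (13R)-6β-acetoxy-13-(triethylsilyloxy)labda-7,14-dien-9-ol (9β-OH drawn) | C=C[C@](C)(O[Si](CC)(CC)CC)CC[C@]1(O)C(C)=C[C@@H](OC(C)=O)[C@H]2C(C)(C)CCC[C@]12C | intermediate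
24 | (13R)-6β-acetoxy-13-(triethylsilyloxy)labda-8,14-dien-7-one | C=C[C@](C)(O[Si](CC)(CC)CC)CCC1=C(C)C(=O)[C@@H](OC(C)=O)[C@H]2C(C)(C)CCC[C@]12C | intermediate
25 | (13R)-6β-acetoxy-13-hydroxylabda-8,14-dien-7-one | C=C[C@](C)(O)CCC1=C(C)C(=O)[C@@H](OC(C)=O)[C@H]2C(C)(C)CCC[C@]12C | target

**Totals**

Total step count: 15. Longest linear sequence: 11 steps (steps 1 to 7 and 12 to 15, from (R)-carvone); the side-chain fragment takes steps 8 to 11.

**Steps most likely to fail**

Step 4 (proposed new method). The tertiary radical may be reduced to the isopropyl group before the phosphonium acceptor captures it, or the formyl group may be lost by retro-Claisen cleavage before the ylide closes. Fallback with known reactions, from 6 back to 10, with ring A closed by metathesis instead: Wittig methylenation of 6 (Ph3P=CH2, THF, −78 to 0 °C) would give 6-ethenyl-2,6-dimethyl-5-(prop-1-en-2-yl)cyclohex-2-en-1-one F1. Markovnikov addition of HBr to its isopropenyl group (HBr, CH2Cl2, 0 °C; the known behaviour of carvone itself) would give the tertiary bromide 5-(2-bromopropan-2-yl)-6-ethenyl-2,6-dimethylcyclohex-2-en-1-one F2. Keck radical allylation (allyltributylstannane, AIBN, benzene, 80 °C) would build the quaternary C-4 as 6-ethenyl-2,6-dimethyl-5-(2-methylpent-4-en-2-yl)cyclohex-2-en-1-one F3. Ring-closing metathesis with second-generation Grubbs catalyst (CH2Cl2, 40 °C) would then join C-1 and C-2 and return to 10.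

Step 6. The oxidation may stall or over-oxidise, because the ene-dione product is itself open to nucleophilic epoxidation by the peroxide, and the allylic methyl may compete. Fallback from 11 back to 12 by enolisation chemistry instead of C–H oxidation: γ-deprotonation of 11 (the only acidic position; LiN(i-Pr)2, then Me3SiCl) would give the silyl dienol ether trimethyl[(2,5,5,8a-tetramethyl-4a,5,6,7,8,8a-hexahydronaphthalen-1-yl)oxy]silane F4. Vinylogous Rubottom oxidation (mCPBA, NaHCO3, CH2Cl2, then mild acidic work-up) would give the γ-hydroxy enone 4-hydroxy-2,5,5,8a-tetramethyl-4a,5,6,7,8,8a-hexahydronaphthalen-1(4H)-one F5 as a C-6 epimer mixture. Dess–Martin oxidation of F5 would give 12.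

Step 14. The hindered tertiary carbinol may be slow to form its chromate ester, or the acidic oxidant may ionise it and cause elimination. Fallback from 23 back to 24 in two non-chromium operations: catalytic 1,3-transposition of the tertiary allylic alcohol with O3ReOSiPh3 (Et2O, −50 to 0 °C, where the free carbinol should react well ahead of the C-13 silyl ether) would give the secondary allylic alcohol (13R)-6β-acetoxy-7-hydroxy-13-(triethylsilyloxy)labda-8,14-diene F6 as a C-7 epimer mixture. This is oxidised without delay with Dess–Martin periodinane to 24.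

**Further compounds**

F1 | step 4 | 6-ethenyl-2,6-dimethyl-5-(prop-1-en-2-yl)cyclohex-2-en-1-one (ethenyl trans to isopropenyl) | O=C1C(C)=CC[C@@H](C(C)=C)[C@]1(C)C=C
F2 | step 4 | 5-(2-bromopropan-2-yl)-6-ethenyl-2,6-dimethylcyclohex-2-en-1-one (ethenyl trans to the C-5 substituent) | O=C1C(C)=CC[C@@H](C(C)(C)Br)[C@]1(C)C=C
F3 | step 4 | 6-ethenyl-2,6-dimethyl-5-(2-methylpent-4-en-2-yl)cyclohex-2-en-1-one (ethenyl trans to the C-5 substituent) | O=C1C(C)=CC[C@@H](C(C)(C)CC=C)[C@]1(C)C=C
F4 | step 6 | trimethyl[(2,5,5,8a-tetramethyl-4a,5,6,7,8,8a-hexahydronaphthalen-1-yl)oxy]silane (trans-fused silyl dienol ether of 11) | C[Si](C)(C)OC1=C(C)C=C[C@H]2C(C)(C)CCC[C@]12C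
F5 | step 6 | 4-hydroxy-2,5,5,8a-tetramethyl-4a,5,6,7,8,8a-hexahydronaphthalen-1(4H)-one, C-4 (labdane C-6) epimer mixture | O=C1C(C)=CC(O)[C@H]2C(C)(C)CCC[C@]12C
F6 | step 14 | (13R)-6β-acetoxy-7-hydroxy-13-(triethylsilyloxy)labda-8,14-diene, C-7 epimer mixture | C=C[C@](C)(O[Si](CC)(CC)CC)CCC1=C(C)C(O)[C@@H](OC(C)=O)[C@H]2C(C)(C)CCC[C@]12C
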